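## The problem

The target is a 2H-chromen-2-one whose benzene ring (C4a, C5, C6, C7, C8, C8a) is substituted at every carbon. C8a carries the lactone oxygen, C8 a methyl, C7 a hydroxyl, C6 a methyl, C5 a (2R,3S)-3-hydroxybutan-2-yl chain, and C4a the lactone ring carbon C4. C3 is bonded to C6' of a (2R)-2-methyl-2,3-dihydro-4H-pyran-4-one.

There are three stereocentres in two groups. In the C5 chain the carbinol centre can set the neighbouring benzylic centre by 1,2-induction. C2' of the pyranone is too far away to be controlled by anything else, so two chiral-pool sources and a convergent union are needed.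

C5 is meta to both ring oxygens, so the chain cannot be put on a resorcinol by electrophilic substitution. The ring has to be built around it.

The dihydropyranone is a β-alkoxy enone: base can open it by elimination of the ring oxygen and reclose it with loss of the C2' configuration. The benzylic centre is epimerisable as long as it is α or γ to a carbonyl group in early intermediates. The side-chain hydroxyl lies three atoms from C4: next to a formyl group at C4a it would close to a lactol and, with the C7 hydroxyl, collapse to a quinone methide. It must therefore stay masked until the C3=C4 bond exists.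

The feature that opens the ring construction is the carbon pattern of the arene. C6–C7–C8 with their two methyl groups are the skeleton of pentan-3-one, and C8a–C4a–C4 is that of a malonate. The arene is thus a dehydrogenated 2,4-dimethylcyclohexane-1,3-dione bearing an ester, and C5 is the β-carbon of an alkylidene malonate made from the side-chain aldehyde.

## Retrosynthesis

(TBS = tert-butyldimethylsilyl throughout.)

**Target 22 from 21.** Only the side-chain O–Si bond is cut. The silyl ether is kept to the very end because the free hydroxyl is incompatible with a formyl group at C4a. Cleavage is asked to proceed under buffered acidic fluoride, since basic fluoride would endanger the dihydropyranone.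

**21 from aldehyde 20 and ester 19.** The C3=C4 bond and the O1–C2 bond are cut (Knoevenagel condensation, then lactonisation). Cutting C4–C4a instead would require a resorcinol without C4 and an acid-promoted ring closure. Cutting C3–C6' would require a metalated vinylogous ester. The chosen cut gives two halves of similar size, each with its own pool-derived stereocentres. The forward reaction must work on a hindered, hydrogen-bonded aldehyde under amine catalysis mild enough to leave C2' alone. Aldehyde 20 is released in the same flask from its bis(aryl silyl ether) 13.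

**19 from 18, and 18 from 16 and 17.** The ring C6'–O bond of the pyranone is cut, giving the δ-silyloxy β,δ-diketo ester 18. Cutting C5–C6 of 18 leads to the acetoacetate dianion from 17 and Weinreb amide 16, which comes from methyl (R)-3-hydroxybutanoate 14 through silyl ether 15. The C–O bond at the stereocentre is never broken. The acylation must stop at the ketone stage, which the Weinreb amide secures.

**13 from 12 and 11.** C4 is already on the ring as an ester, so only its oxidation level changes (ester to alcohol to aldehyde). Reduction of a benzoate with free ortho and para hydroxyls risks loss of the benzylic oxygen through a quinone methide and over-reduction to a methyl group. The phenols are therefore carried as silyl ethers through these two steps.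

**11 from 10 and 9.** The arene is traced to the tricarbonyl 9 by removal of two hydrogens. Going through the bis(silyl enol ether) 10 turns the dehydrogenation into the aromatisation of a cyclohexa-1,3-diene, which is mild, and delivers the phenols already capped for the reduction.

**9 from 6 and 7 (through 8).** The C8–C8a bond (Claisen) and the C5–C6 bond (Michael) are cut. This single operation assembles the ring carbons with C4 attached, from pentan-3-one 7 and alkylidene malonate 6. The precursors are far simpler than any hexasubstituted arene, and the side-chain stereocentres ride through as spectators. The forward reaction needs conjugate addition to outrun γ-deprotonation of 6.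

**6 from 4 and 5, and 4 from 1.** The C=C bond of 6 is cut to aldehyde 4 and diethyl malonate 5. Aldehyde 4 comes from ester 3, silyl ether of the anti-methylated hydroxy ester 2, which is made from ethyl (S)-3-hydroxybutanoate 1. The existing carbinol centre sets the new methyl-bearing centre.

## Roads not taken

**Alternative 1:** Aryne acyl-alkylation. The cut is at the C5–benzylic bond and the C4a–C4 bond. Fluoride (CsF) would turn the silylaryl triflate A1 into the C4a–C5 aryne. The carbanion of dimethyl 2-methylmalonate A2 adds at C5, and the aryl anion at C4a attacks an ester carbonyl and fragments, giving homophthalate A3.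

- Merits: two carbon–carbon bonds are formed on a ring that already has both oxygens, and no dehydrogenation is needed. In this respect it is better than the chosen plan.
- Weak points for this target: A3 is racemic at the benzylic carbon, so both side-chain centres must be created later. A3 has hydrogen where C6 needs a methyl. Two aryl methyl ethers must be cleaved at the end in the presence of the lactone and the vinylogous ester. The C4 ester still needs the same reduction and oxidation.
- Comparison: the chosen plan sets against the shorter arene construction a side chain of defined configuration from the pool, a C6 methyl already in place, and silyl protection that leaves under mild conditions.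

**Alternative 2:** Transposed Pechmann annulation. The cut is at C4–C4a and O1–C2. Under acid, the resorcinol acetate A4 would attack the aminomethylene carbon of enamino ester A5 with its only free ring position. The amine is expelled and the C8a hydroxyl lactonises, giving the O-acetate A6 of the target.

- Merits: the free position is ortho and para to the two hydroxyls, and no oxidation-level change at C4 is needed. The endgame is shorter than the chosen one by about three steps.
- Weak points: the plan does not say how A4, with its meta-placed chiral chain, is made, and that is the hard part of the molecule. The attacking carbon is flanked by the branched chain. Strong acid threatens the vinylogous ester of A5. The acetate of A6 must finally be removed by base or nucleophile next to a base-sensitive pyranone and a lactone.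
- Comparison: the chosen plan spends extra steps on C4 but solves the arene problem, closes the lactone under buffered amine catalysis, and ends with a fluoride deprotection.

**Alternative 3:** Diels–Alder benzannulation. The cut is at C5–C6 and C4a–C8a. The bis(silyloxy)diene A7 and the chiral ynoate A8 would combine thermally. Loss of the methoxy group and hydrolysis of the silyl groups on acidic work-up would give resorcylate A9.

- Merits: the ring arrives aromatic, at the same stage as 11 but without a separate dehydrogenation, and no strongly basic enolate meets a γ-acidic acceptor. On both counts it is at least as good as the chosen plan.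
- Weak points: the cycloaddition must join a diene terminus bearing a methyl group to an alkyne carbon bearing a branched chain, forming a hexasubstituted ring under heat. A8 needs an alkyne homologation and carboxylation of aldehyde 4, with a propargylic stereocentre at risk. A7 needs control of its (3Z) geometry. A9 has free phenols and would still need protection before ester reduction.
- Comparison: the chosen plan uses two bulk chemicals (5 and 7) and a polar addition to a highly electrophilic, unhindered acceptor at −78 °C. Its enol silylation before aromatisation supplies the phenol protection that A9 would need anyway.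

Key step: step 5

Assumption: compounds 8, 9 and 10 are handled as mixtures of epimers and tautomers at the centres formed in step 5, because all of these centres become sp2 in step 7.

Step 1
Reactants: 1 ethyl (S)-3-hydroxybutanoate
Product: 2 ethyl (2S,3S)-3-hydroxy-2-methylbutanoate
Conditions: LiN(i-Pr)2 (2.2 equiv), THF, −50 → −20 °C; MeI, DMPU, −78 → 0 °C; aq. NH4Cl
Reagents that add atoms: iodomethane, CI
Why: Fráter–Seebach alkylation: the dilithium alkoxide–enolate is a rigid chelate and iodomethane enters anti to the C3 methyl group, which sets C2 as S (anti isomer) by 1,2-induction from the pool centre.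

Step 2
Reactants: 2 ethyl (2S,3S)-3-hydroxy-2-methylbutanoate
Product: 3 ethyl (2S,3S)-3-(TBSO)-2-methylbutanoate
Conditions: TBSCl, imidazole, DMF, rt
Reagents that add atoms: tert-butyldimethylsilyl chloride, CC(C)(C)[Si](C)(C)Cl
Why: Standard imidazole-mediated silylation of a secondary alcohol; the silyl ether tolerates the hydride, enolate and oxidant steps and blocks later lactol formation.

Step 3
Reactants: 3 ethyl (2S,3S)-3-(TBSO)-2-methylbutanoate
Product: 4 (2S,3S)-3-(TBSO)-2-methylbutanal
Conditions: i-Bu2AlH (1.1 equiv), CH2Cl2, −78 °C; MeOH, aq. KNaC4H4O6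
Reagents that add atoms: none
Why: Partial ester reduction with i-Bu2AlH; the tetrahedral aluminium hemiacetal, held by chelation to the β-silyloxy oxygen, collapses only on work-up, and the aldehyde is used at once to protect its α-centre.

Step 4
Reactants: 4 (2S,3S)-3-(TBSO)-2-methylbutanal; 5 diethyl malonate
Product: 6 diethyl 2-[(2R,3S)-3-(TBSO)-2-methylbutylidene]malonate
Conditions: TiCl4 (2 equiv), pyridine (4 equiv), THF, 0 °C → rt
Reagents that add atoms: none
Why: Knoevenagel condensation under TiCl4/pyridine (Lehnert conditions): the titanium malonate enolate adds to the activated aldehyde and elimination follows at or below room temperature in a weakly basic medium, which spares the α-centre; the two ester groups are identical, so no alkene isomers arise (the descriptor changes from S to R only through ligand priorities).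

Step 5
Reactants: 6 diethyl 2-[(2R,3S)-3-(TBSO)-2-methylbutylidene]malonate; 7 pentan-3-one
Product: 9 ethyl 6-[(2R,3S)-3-(TBSO)butan-2-yl]-3,5-dimethyl-2,4-dioxocyclohexane-1-carboxylate (ring epimers/enol forms), via Michael adduct keto diester 8 (not isolated)
Conditions: 7 (1.15 equiv), LiN(i-Pr)2 (1.1 equiv), THF, −78 °C; 6, −78 °C; then NaOEt (1.0 equiv), EtOH, −78 → 65 °C; cold 1 M HCl
Reagents that add atoms: none
Why: The kinetic lithium enolate of 7 adds in conjugate fashion to the doubly activated alkene of 6 (Michael addition, forming the later C5–C6 bond) and gives the malonate enolate of 8. Ethoxide in ethanol then equilibrates this anion with the ethyl-side ketone enolate, which attacks one ester carbonyl in a 6-(enolexo)-exo-trig Claisen (Dieckmann-type) closure that forms the later C8–C8a bond and expels ethoxide. The closest known reaction is the dimedone-type Michael–Claisen synthesis of cyclohexane-1,3-diones, here with the roles of enolate and acceptor exchanged. Only the ethyl-side carbon can reach an ester through a six-membered transition state, since the other α-carbon would close a four-membered ring. The product is deprotonated to its tricarbonyl enolate as it forms, which drives the closure and blocks the reverse reaction. The three new ring stereocentres arise without control and need none, because all become sp2 in step 7, while the side-chain centres are spectators. The selectivity that matters is conjugate addition ahead of γ-deprotonation of 6, which would epimerise the side chain or expel silanolate; it is secured by the high electrophilicity of the alkylidene malonate at −78 °C, by the modest basicity of a ketone enolate, and by using no excess amide base. Once 8 has formed, the side-chain methine is no longer acidic.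

Step 6
Reactants: 9 ethyl 6-[(2R,3S)-3-(TBSO)butan-2-yl]-3,5-dimethyl-2,4-dioxocyclohexane-1-carboxylate
Product: 10 ethyl 2,4-bis(TBSO)-6-[(2R,3S)-3-(TBSO)butan-2-yl]-3,5-dimethylcyclohexa-1,3-diene-1-carboxylate
Conditions: TBSOTf (2.6 equiv), Et3N (4 equiv), CH2Cl2, 0 °C → rt
Reagents that add atoms: tert-butyldimethylsilyl trifluoromethanesulfonate, CC(C)(C)[Si](C)(C)OS(=O)(=O)C(F)(F)F
Why: Silyl enol ether formation at both the vinylogous acid and the β-keto ester enol turns the tricarbonyl into a 2,4-bis(silyloxy)cyclohexa-1,3-diene; a regioisomeric dienol ether, if formed, converges in step 7.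

Step 7
Reactants: 10 ethyl 2,4-bis(TBSO)-6-[(2R,3S)-3-(TBSO)butan-2-yl]-3,5-dimethylcyclohexa-1,3-diene-1-carboxylate
Product: 11 ethyl 2,4-bis(TBSO)-6-[(2R,3S)-3-(TBSO)butan-2-yl]-3,5-dimethylbenzoate
Conditions: DDQ (1.2 equiv), 2,4,6-collidine, PhMe, 0 °C → rt
Reagents that add atoms: none
Why: DDQ dehydrogenation of a cyclohexadiene: hydride abstraction from C6 gives a cation stabilised by both silyloxy groups, and loss of the C5 proton to collidine gives the arene, as in the known aromatisation of silyl dienol ethers to aryl silyl ethers; the ring centres of step 5 vanish and the phenol oxygens emerge protected.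

Step 8
Reactants: 11 ethyl 2,4-bis(TBSO)-6-[(2R,3S)-3-(TBSO)butan-2-yl]-3,5-dimethylbenzoate
Product: 12 {2,4-bis(TBSO)-6-[(2R,3S)-3-(TBSO)butan-2-yl]-3,5-dimethylphenyl}methanol
Conditions: i-Bu2AlH (3 equiv), CH2Cl2, −78 → 0 °C; aq. KNaC4H4O6
Reagents that add atoms: none
Why: Ester reduction to the primary alcohol with excess i-Bu2AlH; with both phenols capped the benzylic aluminate cannot ionise to a quinone methide, which is the usual route to over-reduction of hydroxybenzoates.

Step 9
Reactants: 12 {2,4-bis(TBSO)-6-[(2R,3S)-3-(TBSO)butan-2-yl]-3,5-dimethylphenyl}methanol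
Product: 13 2,4-bis(TBSO)-6-[(2R,3S)-3-(TBSO)butan-2-yl]-3,5-dimethylbenzaldehyde
Conditions: Dess–Martin periodinane, CH2Cl2, rt
Reagents that add atoms: none
Why: Dess–Martin oxidation of a benzylic alcohol, which is neutral, tolerant of steric crowding and harmless to silyl ethers.

Step 10
Reactants: 14 methyl (R)-3-hydroxybutanoate
Product: 15 methyl (R)-3-(TBSO)butanoate
Conditions: TBSCl, imidazole, DMF, rt
Reagents that add atoms: tert-butyldimethylsilyl chloride, CC(C)(C)[Si](C)(C)Cl
Why: Standard silylation; the protected hydroxyl cannot interfere with the organometallic steps that follow.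

Step 11
Reactants: 15 methyl (R)-3-(TBSO)butanoate
Product: 16 (R)-3-(TBSO)-N-methoxy-N-methylbutanamide
Conditions: MeNH(OMe)·HCl (1.5 equiv), i-PrMgCl (3 equiv), THF, −20 → 0 °C
Reagents that add atoms: N,O-dimethylhydroxylamine hydrochloride, CNOC.Cl
Why: Weinreb amide formation from an ester with the chloromagnesium amide, a weakly basic nucleophile that does not eliminate the β-silyloxy group.

Step 12
Reactants: 16 (R)-3-(TBSO)-N-methoxy-N-methylbutanamide; 17 methyl acetoacetate
Product: 18 methyl (7R)-7-(TBSO)-3,5-dioxooctanoate (enol forms)
Conditions: 17 (2 equiv), LiN(i-Pr)2 (4 equiv), THF, 0 °C; 16, −78 → 0 °C; cold 1 M HCl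
Reagents that add atoms: none
Why: Acylation of the acetoacetate dianion at its γ-carbon by a Weinreb amide; the chelated tetrahedral intermediate persists until the quench, so neither over-addition nor proton transfer from the acidic product occurs.

Step 13
Reactants: 18 methyl (7R)-7-(TBSO)-3,5-dioxooctanoate
Product: 19 methyl 2-[(2R)-2-methyl-4-oxo-3,4-dihydro-2H-pyran-6-yl]acetate
Conditions: 48% aq. HF, MeCN, 0 °C → rt; then TsOH·H2O (cat.), CH2Cl2, MgSO4, rt
Reagents that add atoms: none
Why: Acidic desilylation frees the C7 hydroxyl, which adds to the C3 ketone (the only carbonyl that gives a six-membered hemiketal), and acid-catalysed dehydration gives the conjugated vinylogous ester; the C–O bond at the stereocentre is untouched, so R is retained.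

Step 14
Reactants: 13 2,4-bis(TBSO)-6-[(2R,3S)-3-(TBSO)butan-2-yl]-3,5-dimethylbenzaldehyde; 19 methyl 2-[(2R)-2-methyl-4-oxo-3,4-dihydro-2H-pyran-6-yl]acetate
Product: 21 5-[(2R,3S)-3-(TBSO)butan-2-yl]-7-hydroxy-6,8-dimethyl-3-[(2R)-2-methyl-4-oxo-3,4-dihydro-2H-pyran-6-yl]-2H-chromen-2-one, via dihydroxy aldehyde 20 (not isolated)
Conditions: KHF2 (2.5 equiv), MeOH, rt; then 19 (1.2 equiv), piperidine (0.3 equiv), AcOH (0.3 equiv), 50 °C
Reagents that add atoms: none
Why: KHF2 in methanol cleaves aryl silyl ethers while leaving alkyl silyl ethers; piperidinium acetate then effects Knoevenagel condensation of the salicylaldehyde (through its iminium ion) with the active methylene of 19, and the C8a phenol lactonises onto the methyl ester, which makes the condensation irreversible; buffered amine catalysis at moderate temperature limits enolisation of the dihydropyranone.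

Step 15
Reactants: 21 5-[(2R,3S)-3-(TBSO)butan-2-yl]-7-hydroxy-6,8-dimethyl-3-[(2R)-2-methyl-4-oxo-3,4-dihydro-2H-pyran-6-yl]-2H-chromen-2-one
Product: 22 7-hydroxy-5-[(2R,3S)-3-hydroxybutan-2-yl]-6,8-dimethyl-3-[(2R)-2-methyl-4-oxo-3,4-dihydro-2H-pyran-6-yl]-2H-chromen-2-one
Conditions: HF·pyridine, THF, pyridine, 0 °C → rt
Reagents that add atoms: none
Why: Fluoride-mediated cleavage of the secondary silyl ether under buffered acidic conditions, which leave the lactone, the vinylogous ester and its C2' centre untouched; no stereocentre is involved.

## Compound list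

1 | ethyl (S)-3-hydroxybutanoate | CCOC(=O)C[C@H](C)O | starting material
2 | ethyl (2S,3S)-3-hydroxy-2-methylbutanoate | CCOC(=O)[C@@H](C)[C@H](C)O | intermediate
3 | ethyl (2S,3S)-3-(tert-butyldimethylsilyloxy)-2-methylbutanoate | CCOC(=O)[C@@H](C)[C@H](C)O[Si](C)(C)C(C)(C)C | intermediate
4 | (2S,3S)-3-(tert-butyldimethylsilyloxy)-2-methylbutanal | O=C[C@@H](C)[C@H](C)O[Si](C)(C)C(C)(C)C | intermediate
5 | diethyl malonate | CCOC(=O)CC(=O)OCC | starting material
6 | diethyl 2-[(2R,3S)-3-(tert-butyldimethylsilyloxy)-2-methylbutylidene]malonate | CCOC(=O)C(C(=O)OCC)=C[C@@H](C)[C@H](C)O[Si](C)(C)C(C)(C)C | intermediate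
7 | pentan-3-one | CCC(=O)CC | starting material
8 | diethyl 2-[(2S,3R)-2-(tert-butyldimethylsilyloxy)-3,5-dimethyl-6-oxooctan-4-yl]malonate (formed as its enolate, mixture at C4 and C5) | CCOC(=O)C(C(=O)OCC)C(C(C)C(=O)CC)[C@@H](C)[C@H](C)O[Si](C)(C)C(C)(C)C | intermediate
9 | ethyl 6-[(2R,3S)-3-(tert-butyldimethylsilyloxy)butan-2-yl]-3,5-dimethyl-2,4-dioxocyclohexane-1-carboxylate (ring epimers and enol forms) | CCOC(=O)C1C(=O)C(C)C(=O)C(C)C1[C@@H](C)[C@H](C)O[Si](C)(C)C(C)(C)C | intermediate
10 | ethyl 2,4-bis(tert-butyldimethylsilyloxy)-6-[(2R,3S)-3-(tert-butyldimethylsilyloxy)butan-2-yl]-3,5-dimethylcyclohexa-1,3-diene-1-carboxylate (epimers at C5 and C6) | CCOC(=O)C1=C(O[Si](C)(C)C(C)(C)C)C(C)=C(O[Si](C)(C)C(C)(C)C)C(C)C1[C@@H](C)[C@H](C)O[Si](C)(C)C(C)(C)C | intermediate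
11 | ethyl 2,4-bis(tert-butyldimethylsilyloxy)-6-[(2R,3S)-3-(tert-butyldimethylsilyloxy)butan-2-yl]-3,5-dimethylbenzoate | CCOC(=O)c1c(O[Si](C)(C)C(C)(C)C)c(C)c(O[Si](C)(C)C(C)(C)C)c(C)c1[C@@H](C)[C@H](C)O[Si](C)(C)C(C)(C)C | intermediate
12 | {2,4-bis(tert-butyldimethylsilyloxy)-6-[(2R,3S)-3-(tert-butyldimethylsilyloxy)butan-2-yl]-3,5-dimethylphenyl}methanol | OCc1c(O[Si](C)(C)C(C)(C)C)c(C)c(O[Si](C)(C)C(C)(C)C)c(C)c1[C@@H](C)[C@H](C)O[Si](C)(C)C(C)(C)C | intermediate
13 | 2,4-bis(tert-butyldimethylsilyloxy)-6-[(2R,3S)-3-(tert-butyldimethylsilyloxy)butan-2-yl]-3,5-dimethylbenzaldehyde | O=Cc1c(O[Si](C)(C)C(C)(C)C)c(C)c(O[Si](C)(C)C(C)(C)C)c(C)c1[C@@H](C)[C@H](C)O[Si](C)(C)C(C)(C)C | intermediate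
14 | methyl (R)-3-hydroxybutanoate | COC(=O)C[C@@H](C)O | starting material
15 | methyl (R)-3-(tert-butyldimethylsilyloxy)butanoate | COC(=O)C[C@@H](C)O[Si](C)(C)C(C)(C)C | intermediate
16 | (R)-3-(tert-butyldimethylsilyloxy)-N-methoxy-N-methylbutanamide | CON(C)C(=O)C[C@@H](C)O[Si](C)(C)C(C)(C)C | intermediate
17 | methyl acetoacetate | COC(=O)CC(C)=O | starting material
18 | methyl (7R)-7-(tert-butyldimethylsilyloxy)-3,5-dioxooctanoate | COC(=O)CC(=O)CC(=O)C[C@@H](C)O[Si](C)(C)C(C)(C)C | intermediate
19 | methyl 2-[(2R)-2-methyl-4-oxo-3,4-dihydro-2H-pyran-6-yl]acetate | COC(=O)CC1=CC(=O)C[C@@H](C)O1 | intermediate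
20 | 6-[(2R,3S)-3-(tert-butyldimethylsilyloxy)butan-2-yl]-2,4-dihydroxy-3,5-dimethylbenzaldehyde | O=Cc1c(O)c(C)c(O)c(C)c1[C@@H](C)[C@H](C)O[Si](C)(C)C(C)(C)C | intermediate
21 | 5-[(2R,3S)-3-(tert-butyldimethylsilyloxy)butan-2-yl]-7-hydroxy-6,8-dimethyl-3-[(2R)-2-methyl-4-oxo-3,4-dihydro-2H-pyran-6-yl]-2H-chromen-2-one | Cc1c(O)c(C)c2oc(=O)c(C3=CC(=O)C[C@@H](C)O3)cc2c1[C@@H](C)[C@H](C)O[Si](C)(C)C(C)(C)C | intermediate
22 | 7-hydroxy-5-[(2R,3S)-3-hydroxybutan-2-yl]-6,8-dimethyl-3-[(2R)-2-methyl-4-oxo-3,4-dihydro-2H-pyran-6-yl]-2H-chromen-2-one | Cc1c(O)c(C)c2oc(=O)c(C3=CC(=O)C[C@@H](C)O3)cc2c1[C@@H](C)[C@H](C)O | target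

## Step count and least certain steps

Total: 15 steps. Longest linear sequence: 11 steps (steps 1–9, 14, 15). The pyranone arm takes 4 steps (10–13).

**Step 5 (key step).** The most likely failure is proton transfer instead of addition: the enolate removes the γ-hydrogen of 6, which epimerises the side-chain centre or expels silanolate. A second failure is a stalled Claisen closure because 8 rests as its unreactive malonate anion. Fallback, from 7 and 6 back to 9: 7 is converted to trimethyl(pent-2-en-3-yloxy)silane F1 (Me3SiCl, Et3N, NaI, MeCN). F1 adds to 6 under TiCl4 in CH2Cl2 at −78 °C (Mukaiyama–Michael addition, no base present). Neutral 8 is isolated and closed separately with NaOEt in refluxing EtOH to give 9.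

**Step 4.** The aldehyde may enolise in the titanium/pyridine medium with loss of the C2 configuration, or 6 may lose silanol after γ-deprotonation. Fallback, from 3 back to 6:
- i-Bu2AlH (2.5 equiv) reduces 3 to (2R,3S)-3-(tert-butyldimethylsilyloxy)-2-methylbutan-1-ol F2.
- I2, PPh3 and imidazole give tert-butyl{[(2S,3S)-4-iodo-3-methylbutan-2-yl]oxy}dimethylsilane F3.
- PPh3 in MeCN at 80 °C gives [(2S,3S)-3-(tert-butyldimethylsilyloxy)-2-methylbutyl]triphenylphosphonium iodide F4.
- Deprotonation with NaN(SiMe3)2 at −78 °C and Wittig reaction with diethyl oxomalonate deliver 6.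

In this sequence the stereocentre is never α to a carbonyl group.

**Step 7 (with step 6).** Double enol silylation of the crowded tricarbonyl may be incomplete, or a silyl group may transfer from the oxocarbenium intermediate to the reduced quinone, giving mixtures of partly silylated arenes. Fallback, from 9 back to 11: heterogeneous dehydrogenation of 9 with Pd/C in refluxing mesitylene gives ethyl 6-[(2R,3S)-3-(tert-butyldimethylsilyloxy)butan-2-yl]-2,4-dihydroxy-3,5-dimethylbenzoate F5. Both phenols are then silylated (TBSOTf, Et3N, CH2Cl2) to 11.

**Step 8.** Hydride delivery to an ester flanked by a silyloxy group and a branched alkyl group may be slow, and the ortho silyl group may migrate from the phenol oxygen to the new benzylic alkoxide, which would uncap the phenol. Fallback, from 9 back to 20: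
- Hydrolysis and decarboxylation (KOH, aq. EtOH, 60 °C; then AcOH) give 5-[(2R,3S)-3-(tert-butyldimethylsilyloxy)butan-2-yl]-2,4-dimethylcyclohexane-1,3-dione F6.
- Pd/C in refluxing mesitylene gives 5-[(2R,3S)-3-(tert-butyldimethylsilyloxy)butan-2-yl]-2,4-dimethylbenzene-1,3-diol F7.
- Ortho-formylation at the single free ring position with MgCl2, Et3N and paraformaldehyde in MeCN (Casnati–Skattebøl formylation) gives 20, which enters the second stage of step 14.

**Step 14.** Condensation may be sluggish at an aldehyde that is doubly ortho-substituted and deactivated by the para phenoxide. On prolonged heating with amine, the dihydropyranone may enolise, open and reclose with loss of the C2' configuration. Fallback, from 13 and 18 back to 22: 20 is isolated after the KHF2 stage and condensed with open-chain 18 (piperidinium acetate, MeOH). The C2 methylene of 18 is more acidic, and 18 has no ring to open. Reversible aldol steps drain through lactonisation to 5-[(2R,3S)-3-(tert-butyldimethylsilyloxy)butan-2-yl]-3-[(5R)-5-(tert-butyldimethylsilyloxy)-3-oxohexanoyl]-7-hydroxy-6,8-dimethyl-2H-chromen-2-one F8. HF·pyridine followed by TsOH then removes both silyl groups and closes the dihydropyranone, giving 22 directly.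

## Further compounds

F1 | step 5 | trimethyl(pent-2-en-3-yloxy)silane | CC=C(CC)O[Si](C)(C)C
F2 | step 4 | (2R,3S)-3-(tert-butyldimethylsilyloxy)-2-methylbutan-1-ol | OC[C@@H](C)[C@H](C)O[Si](C)(C)C(C)(C)C
F3 | step 4 | tert-butyl{[(2S,3S)-4-iodo-3-methylbutan-2-yl]oxy}dimethylsilane | IC[C@@H](C)[C@H](C)O[Si](C)(C)C(C)(C)C
F4 | step 4 | [(2S,3S)-3-(tert-butyldimethylsilyloxy)-2-methylbutyl]triphenylphosphonium iodide | [I-].c1ccccc1[P+](c1ccccc1)(c1ccccc1)C[C@@H](C)[C@H](C)O[Si](C)(C)C(C)(C)C
F5 | step 7 | ethyl 6-[(2R,3S)-3-(tert-butyldimethylsilyloxy)butan-2-yl]-2,4-dihydroxy-3,5-dimethylbenzoate | CCOC(=O)c1c(O)c(C)c(O)c(C)c1[C@@H](C)[C@H](C)O[Si](C)(C)C(C)(C)C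
F6 | step 8 | 5-[(2R,3S)-3-(tert-butyldimethylsilyloxy)butan-2-yl]-2,4-dimethylcyclohexane-1,3-dione | O=C1CC(C(C)C(=O)C1C)[C@@H](C)[C@H](C)O[Si](C)(C)C(C)(C)C
F7 | step 8 | 5-[(2R,3S)-3-(tert-butyldimethylsilyloxy)butan-2-yl]-2,4-dimethylbenzene-1,3-diol | Cc1c(O)cc([C@@H](C)[C@H](C)O[Si](C)(C)C(C)(C)C)c(C)c1O
F8 | step 14 | 5-[(2R,3S)-3-(tert-butyldimethylsilyloxy)butan-2-yl]-3-[(5R)-5-(tert-butyldimethylsilyloxy)-3-oxohexanoyl]-7-hydroxy-6,8-dimethyl-2H-chromen-2-one | Cc1c(O)c(C)c2oc(=O)c(C(=O)CC(=O)C[C@@H](C)O[Si](C)(C)C(C)(C)C)cc2c1[C@@H](C)[C@H](C)O[Si](C)(C)C(C)(C)C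
A1 | alternative 1 | 2,4-dimethoxy-3-methyl-6-(trimethylsilyl)phenyl trifluoromethanesulfonate | COc1cc([Si](C)(C)C)c(OS(=O)(=O)C(F)(F)F)c(OC)c1C
A2 | alternative 1 | dimethyl 2-methylmalonate | COC(=O)C(C)C(=O)OC
A3 | alternative 1 | methyl 2,4-dimethoxy-6-(1-methoxy-1-oxopropan-2-yl)-3-methylbenzoate (racemic) | COC(=O)C(C)c1cc(OC)c(C)c(OC)c1C(=O)OC
A4 | alternative 2 | (2S,3R)-3-(3,5-dihydroxy-2,4-dimethylphenyl)butan-2-yl acetate | Cc1c(O)c(C)c(O)cc1[C@@H](C)[C@H](C)OC(C)=O
A5 | alternative 2 | methyl 3-(dimethylamino)-2-[(2R)-2-methyl-4-oxo-3,4-dihydro-2H-pyran-6-yl]prop-2-enoate | COC(=O)C(=CN(C)C)C1=CC(=O)C[C@@H](C)O1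
A6 | alternative 2 | (2S,3R)-3-{7-hydroxy-6,8-dimethyl-3-[(2R)-2-methyl-4-oxo-3,4-dihydro-2H-pyran-6-yl]-2-oxo-2H-chromen-5-yl}butan-2-yl acetate | Cc1c(O)c(C)c2oc(=O)c(C3=CC(=O)C[C@@H](C)O3)cc2c1[C@@H](C)[C@H](C)OC(C)=O
A7 | alternative 3 | (3Z)-1-methoxy-2-methyl-1,3-bis(trimethylsilyloxy)penta-1,3-diene | COC(O[Si](C)(C)C)=C(C)/C(O[Si](C)(C)C)=C/C
A8 | alternative 3 | methyl (4R,5S)-5-(tert-butyldimethylsilyloxy)-4-methylhex-2-ynoate | COC(=O)C#C[C@@H](C)[C@H](C)O[Si](C)(C)C(C)(C)C
A9 | alternative 3 | methyl 6-[(2R,3S)-3-(tert-butyldimethylsilyloxy)butan-2-yl]-2,4-dihydroxy-3,5-dimethylbenzoate | COC(=O)c1c(O)c(C)c(O)c(C)c1[C@@H](C)[C@H](C)O[Si](C)(C)C(C)(C)C
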